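**Plan**

1. Retrosynthetic cuts, in order: C12–C13 (side chain to butenolide), C8=C17, the O–C12 bond of a C8–O–C12 oxolane, C4–C5 by a retro-[3,3] shift that restores C2–C7, C2–C3 (alkenyl addition to a ketone), and last C9–C10 with C7–C8 (Diels–Alder).
2. Forward: ring B arises first, as the cyclohexene ring of an oxolane-fused bicyclo[2.2.2]octenone made from a masked o-benzoquinone and 2,3-dihydrofuran; ring A closes in the anionic oxy-Cope step; the butenolide is attached last by sp3–sp2 coupling.
3. Enabling feature (labdane numbering throughout): ring A (C1–C5, C10) is cis-fused to ring B (C5–C10), the quaternary C4 (C18 methyl, C19 acetoxymethyl) is bonded to the ring-fusion carbon C5, and C2 is a plain methylene that can carry a temporary carbonyl. This is the cis-octalone pattern that a 2-alkenylbicyclo[2.2.2]oct-5-en-2-ol releases.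
4. Stereochemistry: C10 and C9 (with C8, C7) are set relative to one another by the regio- and endo-selective cycloaddition and made absolute by resolution of the bicyclic ketone; C5 and C4 arise in the boat [3,3] shift, C5 from bonding on the bridge face and C4 from the Z geometry of the alkenyl group.
5. C19 travels as a benzyl ether, because a silyl group could migrate to the cis-disposed carbanion or alkoxide; it is freed during the hydrogenation and acetylated before the oxolane is opened.

Key step: step 7

Assumption: compounds 4–6 are racemic (their SMILES show the enantiomer carried on), and ketone 6 is taken to be separable on a polysaccharide chiral phase, the absolute configuration of 7 being secured by anomalous-dispersion X-ray analysis of a crystalline derivative before scale-up.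

**Route**

Step 1
Reactants: 1 2-methoxy-3-methylphenol; 2 2,3-dihydrofuran
Product: 4 (±)-9,9-dimethoxy-4-methyl-2,3,3a,4,7,7a-hexahydro-4,7-ethano-1-benzofuran-8-one (endo adduct), via dienone ketal 3 (not isolated)
Conditions: PhI(OAc)2 (1.2 equiv), MeOH, 2 (15 equiv), 0 °C → rt, slow addition of 1
Reagents that add atoms: methanol, CO
Why: Oxidative dearomatisation of the guaiacol by the trivalent iodine reagent gives the o-quinone monoketal, which reacts as an electron-poor diene in an inverse-electron-demand Diels–Alder reaction; the nucleophilic C3 of the enol ether bonds to the methyl-bearing δ-carbon of the dienone (future C10) so that oxygen ends on C8 next to the C7 bridgehead, and the endo transition state places the oxolane ring syn to the new C5=C6 bridge, fixing C10, C9, C8 and C7 relative to one another.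

Step 2
Reactants: 4 (±)-dimethoxy ketone
Product: 6 (±)-4-methyl-2,3,3a,4,7,7a-hexahydro-4,7-ethano-1-benzofuran-8-one, via α-methoxy ketone 5 (not isolated)
Conditions: SmI2 (5 equiv), THF–MeOH, 0 °C → rt
Reagents that add atoms: none
Why: Reductive cleavage of an α-alkoxy ketone by SmI2 (the ketyl expels the neighbouring methoxide and the samarium enolate is protonated by methanol, twice in succession) leaves the C1 methylene; no stereocentre is touched and the bridgehead C7–H cannot enolise.

Step 3
Reactants: 6 (±)-bicyclic ketone
Product: 7 bicyclic ketone of step 2 as the single enantiomer drawn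
Conditions: preparative SFC, amylose tris(3,5-dimethylphenylcarbamate) stationary phase, CO2/MeOH
Reagents that add atoms: none
Why: Resolution of a racemate by chromatography on a chiral stationary phase, for which a rigid, UV-active bicyclic ketone is a favourable case; the enantiomer kept fixes the absolute configuration of C10, C9, C8 and C7 for the rest of the route.

Step 4
Reactants: 8 prop-2-yn-1-ol
Product: 10 (Z)-3-iodo-2-methylprop-2-en-1-ol, via alkenylmagnesium alkoxide 9 (not isolated)
Conditions: MeMgBr (2.5 equiv), CuI (10 mol%), THF, −10 °C → rt; then I2, −78 → 0 °C; aq NH4Cl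
Reagents that add atoms: methylmagnesium bromide, C[Mg]Br; iodine, II
Why: Copper-catalysed anti-carbomagnesiation of the propargylic alkoxide delivers methyl to the internal carbon and magnesium to the terminal carbon cis to the CH2O group (O–Mg chelate), and iodinolysis with retention gives the Z iodide.

Step 5
Reactants: 10 (Z)-3-iodo-2-methylprop-2-en-1-ol
Product: 11 benzyl (Z)-3-iodo-2-methylprop-2-enyl ether
Conditions: NaH, BnBr, Bu4NI (catalytic), THF, 0 °C → rt
Reagents that add atoms: benzyl bromide, BrCc1ccccc1
Why: Williamson etherification of the primary alkoxide (the iodoalkene has no β-hydrogen for elimination); benzyl is preferred to silyl because silicon on this Z-oxygen could migrate to the alkenyl carbanion of step 6 or to the tertiary alkoxide of step 7, and because benzyl is removed without an extra step in step 8.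

Step 6
Reactants: 11 benzyl (Z)-iodoalkenyl ether; 7 enantiopure bicyclic ketone
Product: 13 8-[(Z)-3-benzyloxy-2-methylprop-1-enyl]-4-methyl-2,3,3a,4,7,7a-hexahydro-4,7-ethano-1-benzofuran-8-ol (alkenyl group syn to the 5,6-olefin), via alkenyllithium 12 (not isolated)
Conditions: 11 (1.5 equiv), t-BuLi (3.0 equiv), Et2O, −78 °C; then 7, −78 → −40 °C; aq NH4Cl
Reagents that add atoms: none
Why: Iodine–lithium exchange proceeds with retention of the Z geometry and the alkenyllithium undergoes 1,2-addition to the C2 ketone from the face of the C5=C6 bridge, which is more open than the face under the C8–C9 bridge whose hydrogens point at the carbonyl, so the alkenyl group ends syn to C5=C6 as the [3,3] shift requires.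

Step 7
Reactants: 13 bridged alkenyl carbinol
Product: 16 19-O-benzyl cis-octalone (2-oxo-6-ene carrying the C8–O–C12 oxolane), via potassium alkoxide 14 (not isolated), via potassium enolate 15 (not isolated)
Conditions: KH (3 equiv), 18-crown-6 (3 equiv), THF, 0 °C → rt (→ 50 °C if slow); aq NH4Cl, −78 °C
Reagents that add atoms: none
Why: KH with 18-crown-6 turns 13 into the naked tertiary alkoxide 14, whose oxyanion weakens the adjacent C2–C7 bond and drives a concerted [3,3] sigmatropic shift (anionic oxy-Cope rearrangement) across the 1,5-diene C4=C3–C2–C7–C6=C5, so that C2–C7 breaks, C4–C5 forms and enolate 15 is protonated on work-up at C3, which is not a stereocentre. The closest known reaction type is the alkoxide-accelerated oxy-Cope rearrangement of 2-vinylbicyclo[2.2.2]oct-5-en-2-ols to cis-fused octalones. Ring A (C1, C2, C3, C4, C5, C10) closes as a six-membered ring by this pericyclic C4–C5 bond formation through a six-centre boat array, while ring B is released from the bicycle as a cyclohexene with its olefin moved to C6=C7. C5 is controlled by the bicycle, since the alkenyl terminus can reach C5 only on the face turned toward the former C1–C2 bridge, which leaves H5 on the same side as the C20 methyl (cis fusion). C4 is controlled by olefin geometry, since in the boat the Z substituent (C19, CH2OBn) lies inside and ends cis to H5 while the E methyl (C18) ends trans. The step needs boat over chair (a chair would force C3 toward C1 and is geometrically excluded), [3,3] over [1,3] shift or fragmentation (secured by the held, overlapping diene and the low temperature) and an unchanged Z geometry; the benzyl ether cannot migrate to the alkoxide and C10, C9 and C8 take no part.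

Step 8
Reactants: 16 19-O-benzyl cis-octalone
Product: 17 saturated keto alcohol (C6–C7 reduced, C19–OH free)
Conditions: H2 (1 atm), Pd/C (10 wt% Pd on carbon), EtOH, rt
Reagents that add atoms: none
Why: Catalytic hydrogenation saturates the cis-disubstituted C6=C7 olefin (both carbons become methylenes, so no stereocentre arises) and hydrogenolysis of the benzyl ether follows in the same flask; olefin saturation in a neutral solvent should outrun hydrogenolysis of the allylic C8–O bond.

Step 9
Reactants: 17 saturated keto alcohol
Product: 19 tricyclic alcohol with C2 as methylene, via hydrazone 18 (not isolated)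
Conditions: N2H4·H2O, KOH, diethylene glycol, 130 °C then 195 °C with removal of water
Reagents that add atoms: none
Why: Wolff–Kishner reduction in the Huang-Minlon procedure (hydrazone formation, then base-induced loss of dinitrogen) removes the C2 carbonyl; both α-carbons are methylenes, so nothing can epimerise, and the ether and alcohol are inert to hot alkali.

Step 10
Reactants: 19 tricyclic alcohol
Product: 20 C19 acetate
Conditions: Ac2O, pyridine, DMAP (catalytic), CH2Cl2, rt
Reagents that add atoms: acetic anhydride, CC(=O)OC(C)=O
Why: DMAP-catalysed acylation of the only hydroxyl group, a neopentyl primary alcohol, installs the acetate of the target, which then serves as its own protecting group.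

Step 11
Reactants: 20 C19 acetate
Product: 22 12-bromo-8-hydroxy acetate, via dimethylborinate 21 (not isolated)
Conditions: Me2BBr (2.5 equiv), Et3N (0.2 equiv), CH2Cl2, 0 °C → rt; aq NaHCO3
Reagents that add atoms: bromodimethylborane, CB(C)Br
Why: Lewis-acid ether cleavage in which boron binds the ring oxygen and bromide opens the oxonium by SN2 attack at the primary C12 instead of the secondary ring carbon C8, so the C8–O bond is kept and the acetate, inert to this reagent, survives.

Step 12
Reactants: 22 bromo alcohol
Product: 23 12-bromo-8-ketone
Conditions: Dess–Martin periodinane, NaHCO3, CH2Cl2, 0 °C → rt (22 used without storage)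
Reagents that add atoms: none
Why: Dess–Martin oxidation of the secondary C8 alcohol under buffered, non-basic conditions should spare the primary bromide and the acetate and should not epimerise C9 or close the γ-bromo ketone to a cyclopropane.

Step 13
Reactants: 23 bromo ketone
Product: 24 12-bromo-8(17)-ene
Conditions: CH2Br2, Zn, TiCl4, THF (reagent formed at −40 → 5 °C); then 23, CH2Cl2, 0 °C → rt
Reagents that add atoms: dibromomethane, BrCBr
Why: Lombardo methylenation, whose non-basic gem-dimetallic reagent is suited to hindered, enolisable ketones, so C9 keeps its configuration, no enolate is formed that could displace the γ-bromide, and ester and alkyl bromide are left alone.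

Step 14
Reactants: 25 furan-2(5H)-one
Product: 27 3-bromofuran-2(5H)-one, via dibromolactone 26 (not isolated)
Conditions: Br2, CH2Cl2, 0 °C → rt; then Et3N, 0 °C
Reagents that add atoms: bromine, BrBr
Why: Bromine addition to the enoate followed by amine-induced E1cB loss of HBr (acidic α-proton, β-bromide) gives the α-bromobutenolide.

Step 15
Reactants: 24 12-bromo-8(17)-ene; 27 3-bromofuran-2(5H)-one
Product: 29 target CNP0350004.1, via alkylzinc bromide 28 (not isolated)
Conditions: Zn dust, I2 (5 mol%), DMA, 80 °C; solution decanted from excess Zn; then 27, PdCl2(dppf) (5 mol%), THF–DMA, rt → 45 °C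
Reagents that add atoms: none
Why: Negishi coupling in which zinc inserts into the primary C12–Br bond to give an ester-tolerant alkylzinc bromide and zerovalent palladium, formed in situ, joins it to the α-bromo enoate by oxidative addition, transmetallation and reductive elimination (the wide-bite-angle diphosphine disfavours β-hydride loss), forming C12–C13 without touching any stereocentre.

**Compound list**

1 | 2-methoxy-3-methylphenol | COc1c(C)cccc1O | starting material
2 | 2,3-dihydrofuran | C1=COCC1 | starting material
3 | 6,6-dimethoxy-5-methylcyclohexa-2,4-dien-1-one (masked o-benzoquinone, not isolated) | COC1(OC)C(C)=CC=CC1=O | intermediate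
4 | (±)-9,9-dimethoxy-4-methyl-2,3,3a,4,7,7a-hexahydro-4,7-ethano-1-benzofuran-8-one; oxolane cis-fused and syn to the 5,6-double bond (endo adduct); methyl bridgehead = labdane C10; racemate | C[C@@]12C(OC)(OC)C(=O)[C@@H](C=C1)[C@H]3OCC[C@@H]23 | intermediate
5 | (±)-9-methoxy-4-methyl-2,3,3a,4,7,7a-hexahydro-4,7-ethano-1-benzofuran-8-one (methoxy carbon = labdane C1, configuration there undefined; not isolated) | C[C@@]12C(OC)C(=O)[C@@H](C=C1)[C@H]3OCC[C@@H]23 | intermediate
6 | (±)-4-methyl-2,3,3a,4,7,7a-hexahydro-4,7-ethano-1-benzofuran-8-one, oxolane syn to the 5,6-double bond; racemate | C[C@@]12CC(=O)[C@@H](C=C1)[C@H]3OCC[C@@H]23 | intermediate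
7 | 4-methyl-2,3,3a,4,7,7a-hexahydro-4,7-ethano-1-benzofuran-8-one, single enantiomer as drawn | C[C@@]12CC(=O)[C@@H](C=C1)[C@H]3OCC[C@@H]23 | intermediate
8 | prop-2-yn-1-ol | C#CCO | starting material
9 | bromomagnesium (Z)-3-(bromomagnesio)-2-methylprop-2-en-1-olate (not isolated) | Br[Mg]/C=C(/C)CO[Mg]Br | intermediate
10 | (Z)-3-iodo-2-methylprop-2-en-1-ol | I/C=C(/C)CO | intermediate
11 | benzyl (Z)-3-iodo-2-methylprop-2-enyl ether | I/C=C(/C)COCc1ccccc1 | intermediate
12 | (Z)-3-benzyloxy-2-methylprop-1-enyllithium (not isolated) | [Li]/C=C(/C)COCc1ccccc1 | intermediate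
13 | 8-[(Z)-3-benzyloxy-2-methylprop-1-enyl]-4-methyl-2,3,3a,4,7,7a-hexahydro-4,7-ethano-1-benzofuran-8-ol; alkenyl group syn to the 5,6-double bond, hydroxyl toward the oxolane-bearing bridge (carbinol carbon = labdane C2) | C[C@@]12C[C@@](O)(/C=C(/C)COCc4ccccc4)[C@@H](C=C1)[C@H]3OCC[C@@H]23 | intermediate
14 | potassium alkoxide of 13 (not isolated) | C[C@@]12C[C@@]([O-])(/C=C(/C)COCc4ccccc4)[C@@H](C=C1)[C@H]3OCC[C@@H]23.[K+] | intermediate
15 | potassium C2–C3 enolate of 16 (not isolated) | C[C@@]12CC([O-])=C[C@@](C)(COCc4ccccc4)[C@@H]1C=C[C@H]3OCC[C@@H]23.[K+] | intermediate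
16 | cis-fused octalone: ring A 2-ketone, ring B C6=C7 olefin, oxolane C8–O–C12 cis-fused at C8/C9, C4 bearing β-CH3 (C18) and α-CH2OBn (C19); H5, C20 methyl, C19, C11 and O8 all α | C[C@@]12CC(=O)C[C@@](C)(COCc4ccccc4)[C@@H]1C=C[C@H]3OCC[C@@H]23 | intermediate
17 | keto alcohol: as 16 with C6–C7 saturated and free C19–OH | C[C@@]12CC(=O)C[C@@](C)(CO)[C@@H]1CC[C@H]3OCC[C@@H]23 | intermediate
18 | C2 hydrazone of 17 (not isolated) | C[C@@]12CC(=NN)C[C@@](C)(CO)[C@@H]1CC[C@H]3OCC[C@@H]23 | intermediate
19 | tricyclic alcohol: cis-decalin with C8–O–C12 oxolane, C2 methylene, free C19–OH; H5, C20, C19, C11, O8 all α | C[C@@]12CCC[C@@](C)(CO)[C@@H]1CC[C@H]3OCC[C@@H]23 | intermediate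
20 | C19 acetate of 19 | C[C@@]12CCC[C@@](C)(COC(C)=O)[C@@H]1CC[C@H]3OCC[C@@H]23 | intermediate
21 | C8 O-dimethylborinate of 22 (not isolated) | C[C@@]12CCC[C@@](C)(COC(C)=O)[C@@H]1CC[C@@H](OB(C)C)[C@H]2CCBr | intermediate
22 | bromo alcohol: 19-acetoxy-12-bromo cis-decalin with 8α-OH, side chain CH2CH2Br on C9 (α) | C[C@@]12CCC[C@@](C)(COC(C)=O)[C@@H]1CC[C@@H](O)[C@H]2CCBr | intermediate
23 | 19-acetoxy-12-bromo-8-ketone | C[C@@]12CCC[C@@](C)(COC(C)=O)[C@@H]1CCC(=O)[C@H]2CCBr | intermediate
24 | 19-acetoxy-12-bromo-8(17)-ene (exocyclic methylene on C8) | C[C@@]12CCC[C@@](C)(COC(C)=O)[C@@H]1CCC(=C)[C@H]2CCBr | intermediate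
25 | furan-2(5H)-one | O=C1OCC=C1 | starting material
26 | 3,4-dibromodihydrofuran-2(3H)-one (not isolated) | O=C1OCC(Br)C1Br | intermediate
27 | 3-bromofuran-2(5H)-one | O=C1OCC=C1Br | intermediate
28 | C12 alkylzinc bromide from 24 (not isolated) | C[C@@]12CCC[C@@](C)(COC(C)=O)[C@@H]1CCC(=C)[C@H]2CC[Zn]Br | intermediate
29 | CNP0350004.1: [1,4a-dimethyl-6-methylidene-5-[2-(2-oxo-2,5-dihydrofuran-3-yl)ethyl]decahydronaphthalen-1-yl]methyl acetate, cis-fused 19-acetoxy-labda-8(17),13-dien-16,15-olide with H5, C20 methyl, C19 and the C9 side chain all α | C[C@@]12CCC[C@@](C)(COC(C)=O)[C@@H]1CCC(=C)[C@H]2CCC3=CCOC3=O | target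

**Step count**

Total: 15 steps. Longest linear sequence: 12 steps (steps 1–3, 6–13 and 15) from 2-methoxy-3-methylphenol.

**Steps most likely to fail, and fallbacks**

Step 7. The Z benzyloxymethyl group has to sit in the inside position of the boat, close to C1 and C10. The shift may therefore be slowed so far that alkoxide-driven channels take over: heterolysis of C2–C7 followed by proton return, or base-induced isomerisation. The fallback gives up charge acceleration and uses the neutral thermal oxy-Cope rearrangement of a silyl ether. It sets out from 13, which would be silylated (N-trimethylsilylimidazole, CH2Cl2) to the trimethylsilyl ether F1. Heating F1 in degassed o-dichlorobenzene at 200–230 °C in base-washed sealed glass should give, through the same boat array and hence with the same C4/C5 outcome, the trimethylsilyl enol ether F2. Mild hydrolysis (dilute HCl, THF) would return the route at 16.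

Step 15. The electron-poor bromobutenolide may be consumed by conjugate addition or halogen–zinc exchange before transmetallation, and the hot zinc insertion may erode the bromide by protonation or elimination. The fallback forms C12–C13 by enolate alkylation instead of cross-coupling. It sets out from 24, which a Finkelstein exchange (NaI, acetone) would convert into the iodide F3. The lithium enolate of commercial 3-(phenylsulfanyl)oxolan-2-one (LiHMDS, THF–DMPU, −78 → −20 °C) would be alkylated with F3 to the sulfide lactone F4. One equivalent of mCPBA at −78 °C would give the sulfoxide F5. Thermal syn-elimination of benzenesulfenic acid toward the ring methylene (toluene, CaCO3, 110 °C) should then give the endocyclic butenolide and so arrive at 29.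

Step 1. Self-dimerisation of the dienone ketal, together with loss of the acid-labile enol ether to methanol addition, may outrun the cross-cycloaddition, and the methyl group on the reacting diene terminus may slow the desired bond formation further. The fallback separates oxidation from cycloaddition by using a halogen-blocked dienone. It sets out from 1, which would be brominated para to the hydroxyl (Bu4NBr3, CH2Cl2–MeOH) to 4-bromo-2-methoxy-3-methylphenol F6. Oxidation with PhI(OAc)2 in MeOH would give the bromo dienone ketal F7, a type that resists dimerisation and can be freed of methanol and acetic acid. Heating F7 with neat 2 (60–80 °C) should give the bromo cycloadduct F8 with the same regio- and endo-selectivity. Radical reduction of the alkenyl bromide (Bu3SnH, AIBN, toluene, 80 °C) would return the route at 4.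

**Further compounds**

F1 | step 7 | trimethylsilyl ether of carbinol 13 | C[C@@]12C[C@@](O[Si](C)(C)C)(/C=C(/C)COCc4ccccc4)[C@@H](C=C1)[C@H]3OCC[C@@H]23
F2 | step 7 | C2–C3 trimethylsilyl enol ether of 16 | C[C@@]12CC(O[Si](C)(C)C)=C[C@@](C)(COCc4ccccc4)[C@@H]1C=C[C@H]3OCC[C@@H]23
F3 | step 15 | 19-acetoxy-12-iodo-8(17)-ene | C[C@@]12CCC[C@@](C)(COC(C)=O)[C@@H]1CCC(=C)[C@H]2CCI
F4 | step 15 | 3-alkyl-3-(phenylsulfanyl)oxolan-2-one (sulfide lactone, mixture at the lactone α-carbon) | C[C@@]12CCC[C@@](C)(COC(C)=O)[C@@H]1CCC(=C)[C@H]2CCC3(Sc4ccccc4)CCOC3=O
F5 | step 15 | 3-alkyl-3-(phenylsulfinyl)oxolan-2-one (sulfoxide, mixture of diastereomers) | C[C@@]12CCC[C@@](C)(COC(C)=O)[C@@H]1CCC(=C)[C@H]2CCC3(S(=O)c4ccccc4)CCOC3=O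
F6 | step 1 | 4-bromo-2-methoxy-3-methylphenol | COc1c(C)c(Br)ccc1O
F7 | step 1 | 4-bromo-6,6-dimethoxy-5-methylcyclohexa-2,4-dien-1-one | COC1(OC)C(C)=C(Br)C=CC1=O
F8 | step 1 | (±)-5-bromo-9,9-dimethoxy-4-methyl-2,3,3a,4,7,7a-hexahydro-4,7-ethano-1-benzofuran-8-one (endo adduct, racemate) | C[C@@]12C(OC)(OC)C(=O)[C@@H](C=C1Br)[C@H]3OCC[C@@H]23
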